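**Retrosynthetic overview**

- The depside is cut so that ring B (the chlorinated acid ring) disappears entirely, leaving an aryl 4-chloroacetoacetate on the 4-oxygen of methyl orsellinate (ring A, bought). That ester bond comes from capture of chloroacetylketene, released from chloroacetyl Meldrum's acid, by the 4-OH of ring A.
- Ring B is then assembled on this ester by a formal [3+3] cyclocondensation. Bonds C3–C4 and C1–C6 are formed between the 4-chloro-1,3-bis(silyloxy)diene of the ester and 4,4-dimethoxybut-3-en-2-one.
- The strategy rests on this feature of ring B: C1 with the depside carbonyl carbon, C2–OH and C3–Cl are the four carbons of a 4-chloroacetoacetyl unit, while C4–OMe, C5–H and C6–CH3 are an acetoacetyl unit at the ketene acetal oxidation level. Chlorine, methoxy and methyl therefore arrive in place, with no arene chlorination and no esterification of a hindered benzoic acid.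
- Ring order: ring A is bought, the depside ester is made second, and ring B is closed last. The target has no stereocentre.

Key step: step 6

Remark: the enol ether double bonds of 7, 8, 9 and 13 and the sp3 centres of 13 and 14 are expected to form without control and are erased on aromatization, so their SMILES carry no stereodescriptors.

**Route**

Step 1
Reactants: 1 Meldrum's acid; 2 chloroacetyl chloride
Product: 3 5-(2-chloro-1-hydroxyethylidene)-2,2-dimethyl-1,3-dioxane-4,6-dione (chloroacetyl Meldrum's acid in its enol form)
Conditions: pyridine (2 equiv), CH2Cl2, 0 °C to rt; dilute aq HCl wash; used crude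
Reagents that add atoms: none
Why: C-acylation of the very acidic Meldrum's acid by an acid chloride with pyridine is the standard entry to 5-acyl Meldrum's acids, and the chloromethyl group is not touched at this temperature.

Step 2
Reactants: 3 chloroacetyl Meldrum's acid; 4 methyl orsellinate (methyl 2,4-dihydroxy-6-methylbenzoate)
Product: 6 methyl 4-[(4-chloro-3-oxobutanoyl)oxy]-2-hydroxy-6-methylbenzoate, via chloroacetylketene 5 (not isolated)
Conditions: 4 (1.2 equiv), toluene, 95 °C, 3 added in portions
Reagents that add atoms: none
Why: Thermal fragmentation of the acyl Meldrum's acid (loss of acetone and CO2) should give the acylketene, which is captured under neutral conditions by the free 4-OH of 4, while the 2-OH is hydrogen-bonded to the neighbouring ester carbonyl and should stay unacylated (acylketene trapping by a phenol).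

Step 3
Reactants: 6 methyl 4-[(4-chloro-3-oxobutanoyl)oxy]-2-hydroxy-6-methylbenzoate
Product: 7 methyl 4-{[4-chloro-3-(trimethylsilyloxy)but-2-enoyl]oxy}-6-methyl-2-(trimethylsilyloxy)benzoate (E/Z mixture)
Conditions: Me3SiCl (3 equiv), Et3N (3 equiv), toluene, rt, 48 h; filtration under argon; used crude
Reagents that add atoms: chlorotrimethylsilane, C[Si](C)(C)Cl
Why: O-silylation of the strongly enolized β-keto ester and of the ring A phenol with Me3SiCl/Et3N (silyl enol ether formation) should give the conjugated 3-silyloxy enoate and remove the only acidic OH before the amide base is used.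

Step 4
Reactants: 7 methyl 4-{[4-chloro-3-(trimethylsilyloxy)but-2-enoyl]oxy}-6-methyl-2-(trimethylsilyloxy)benzoate
Product: 9 methyl 4-{[4-chloro-1,3-bis(trimethylsilyloxy)buta-1,3-dien-1-yl]oxy}-6-methyl-2-(trimethylsilyloxy)benzoate, via lithium dienolate 8 (not isolated)
Conditions: LiN(iPr)2 (1.1 equiv) added to 7 and Me3SiCl (1.5 equiv), THF, −78 °C; then pentane, filtration under argon; used crude, kept cold and dry
Reagents that add atoms: chlorotrimethylsilane, C[Si](C)(C)Cl
Why: Kinetic γ-deprotonation of a 3-silyloxy enoate by a hindered lithium amide followed by O-silylation is the standard preparation of 1,3-bis(silyloxy)-1,3-dienes of the Chan type, including 4-chloro ones; the γ-CHCl protons are far more acidic than the benzylic methyl of ring A, and the internal quench at −78 °C gives the aryl ester dienolate no time to expel aryloxide.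

Step 5
Reactants: 10 1,1-dimethoxyethene (ketene dimethyl acetal); 11 acetyl chloride
Product: 12 4,4-dimethoxybut-3-en-2-one
Conditions: Et3N, Et2O, 0 °C to rt; filtration; distillation under reduced pressure
Reagents that add atoms: none
Why: The electron-rich ketene acetal is C-acylated by the acid chloride and the oxocarbenium intermediate loses a proton to Et3N, which should give the push-pull β,β-dimethoxy enone (acylation of a ketene acetal).

Step 6
Reactants: 9 methyl 4-{[4-chloro-1,3-bis(trimethylsilyloxy)buta-1,3-dien-1-yl]oxy}-6-methyl-2-(trimethylsilyloxy)benzoate; 12 4,4-dimethoxybut-3-en-2-one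
Product: 15 methyl 4-[(3-chloro-2-hydroxy-4-methoxy-6-methylbenzoyl)oxy]-2-hydroxy-6-methylbenzoate, via open-chain Michael adduct 13 (not isolated), via cyclohexenone aldol 14 (not isolated)
Conditions: 12 (1.5 equiv), TiCl4 (2 equiv), CH2Cl2, 4 Å molecular sieves, −78 °C to rt; then 1 M aq HCl, THF, rt
Reagents that add atoms: none
Why: Coordination of TiCl4 to the carbonyl oxygen of 12 turns the push-pull alkene into an O-titanated dimethoxyallyl cation whose (MeO)2C terminus is the electrophilic site; the ClCH= terminus of diene 9 adds there (vinylogous Mukaiyama–Michael addition) and one methoxy group is expelled, so adduct 13 carries a β-methoxy enone that already holds the C4–OMe of ring B. The central carbon of the former diene, still an enol silane, then adds to the activated methyl ketone in a 6-(enolexo)-exo-trig Mukaiyama aldol closure of ring B to give 14 (counted from the ester-side silyl ketene acetal; after a 1,5-silyl shift the same closure counts as 6-(enolendo)-exo-trig, which is also allowed), and loss of the tertiary oxygen with enolization of the ring ketone should give the aromatic ring. The closest known reaction type is the TiCl4-mediated formal [3+3] cyclocondensation of 1,3-bis(silyloxy)-1,3-dienes with 1,3-dielectrophiles (Chan–Brownbridge salicylate synthesis), which is established for 4-chloro dienes and for β,β-dialkoxy enones. No stereocentre is created that survives, since the CHCl and carbinol centres of 13 and 14 vanish on aromatization. The selectivity demanded is the head-to-tail orientation of the two three-carbon pieces, and the diene itself should secure it: its terminal carbon is the most nucleophilic site and reacts first at the acetal carbon of 12 (bond C3–C4), leaving the central carbon to close on the ketone (bond C1–C6), so that Cl sits between OH and OMe and CH3 sits next to the ester. The crowded depside ester is already present before the ring exists, both esters should be inert to TiCl4 at low temperature, and the acidic work-up hydrolyses the three silyl ethers.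

**Compound list**

1 | Meldrum's acid (2,2-dimethyl-1,3-dioxane-4,6-dione) | CC1(C)OC(=O)CC(=O)O1 | starting material
2 | chloroacetyl chloride | ClCC(=O)Cl | starting material
3 | 5-(2-chloro-1-hydroxyethylidene)-2,2-dimethyl-1,3-dioxane-4,6-dione (chloroacetyl Meldrum's acid, enol form) | CC1(C)OC(=O)C(=C(O)CCl)C(=O)O1 | intermediate
4 | methyl orsellinate (methyl 2,4-dihydroxy-6-methylbenzoate) | COC(=O)c1c(C)cc(O)cc1O | starting material
5 | chloroacetylketene (4-chlorobut-1-ene-1,3-dione) | O=C=CC(=O)CCl | intermediate
6 | methyl 4-[(4-chloro-3-oxobutanoyl)oxy]-2-hydroxy-6-methylbenzoate | COC(=O)c1c(C)cc(OC(=O)CC(=O)CCl)cc1O | intermediate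
7 | methyl 4-{[4-chloro-3-(trimethylsilyloxy)but-2-enoyl]oxy}-6-methyl-2-(trimethylsilyloxy)benzoate (E/Z mixture) | COC(=O)c1c(C)cc(OC(=O)C=C(O[Si](C)(C)C)CCl)cc1O[Si](C)(C)C | intermediate
8 | lithium dienolate of 7 (lithium 1-aryloxy-4-chloro-3-(trimethylsilyloxy)buta-1,3-dien-1-olate, aryl = 4-methoxycarbonyl-5-methyl-3-(trimethylsilyloxy)phenyl) | COC(=O)c1c(C)cc(OC(O[Li])=CC(O[Si](C)(C)C)=CCl)cc1O[Si](C)(C)C | intermediate
9 | methyl 4-{[4-chloro-1,3-bis(trimethylsilyloxy)buta-1,3-dien-1-yl]oxy}-6-methyl-2-(trimethylsilyloxy)benzoate (mixture of double bond isomers) | COC(=O)c1c(C)cc(OC(O[Si](C)(C)C)=CC(O[Si](C)(C)C)=CCl)cc1O[Si](C)(C)C | intermediate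
10 | 1,1-dimethoxyethene (ketene dimethyl acetal) | C=C(OC)OC | starting material
11 | acetyl chloride | CC(=O)Cl | starting material
12 | 4,4-dimethoxybut-3-en-2-one | CC(=O)C=C(OC)OC | intermediate
13 | methyl 4-{[4-chloro-5-methoxy-3,7-dioxo-1-(trimethylsilyloxy)octa-1,5-dien-1-yl]oxy}-6-methyl-2-(trimethylsilyloxy)benzoate (open-chain Michael adduct, racemic at the CHCl carbon, shown as the silyl ketene acetal) | COC(=O)c1c(C)cc(OC(O[Si](C)(C)C)=CC(=O)C(Cl)C(OC)=CC(C)=O)cc1O[Si](C)(C)C | intermediate
14 | 4-methoxycarbonyl-5-methyl-3-(trimethylsilyloxy)phenyl 3-chloro-6-hydroxy-4-methoxy-6-methyl-2-oxocyclohex-4-ene-1-carboxylate (cyclic aldol, mixture of diastereomers, shown as the free tertiary alcohol of its titanium alkoxide) | COC(=O)c1c(C)cc(OC(=O)C2C(=O)C(Cl)C(OC)=CC2(C)O)cc1O[Si](C)(C)C | intermediate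
15 | methyl 4-[(3-chloro-2-hydroxy-4-methoxy-6-methylbenzoyl)oxy]-2-hydroxy-6-methylbenzoate (CNP0146021.0) | COC(=O)c1c(C)cc(OC(=O)c2c(C)cc(OC)c(Cl)c2O)cc1O | target

**Summary**

Total step count: 6. Longest linear sequence: 5 steps (steps 1, 2, 3, 4 and 6); step 5 is a one-step side branch.

Steps most likely to fail, with fallbacks:

1. Step 6. The β-keto aryl ester intermediates may expel the ring A aryloxide (acylketene formation) or be cleaved by the liberated methoxide before ring B is aromatic. The ring A salicylate may also tie up the Lewis acid, so that the attack of the chlorinated diene terminus becomes too slow. The fallback takes the aryl ester out of the cyclocondensation and makes the depside bond afterwards. It sets out from 3, uses 12 and 4 from the main route, and comes back at 15.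
   - Heating 3 with benzyl alcohol in toluene should give benzyl 4-chloro-3-oxobutanoate F1.
   - Me3SiCl/Et3N should convert it into benzyl 4-chloro-3-(trimethylsilyloxy)but-2-enoate F2.
   - LiN(iPr)2 and Me3SiCl at −78 °C should then give 1-benzyloxy-4-chloro-1,3-bis(trimethylsilyloxy)buta-1,3-diene F3.
   - TiCl4-mediated cyclocondensation of this alkyl ester diene with 12 should give benzyl 3-chloro-2-hydroxy-4-methoxy-6-methylbenzoate F4.
   - Hydrogenolysis (H2, Pd/C, ethyl acetate, stopped after one equivalent of hydrogen so that the C–Cl bond is kept) should free 3-chloro-2-hydroxy-4-methoxy-6-methylbenzoic acid F5.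
   - The acid and 4 are then joined with trifluoroacetic anhydride in toluene, the classical depside esterification, which should acylate the free 4-OH of 4 and give 15.

2. Step 4. The lithium dienolate of an aryl ester may lose aryloxide to give a vinylketene, the amide may deprotonate the benzylic methyl of ring A, or it may attack the aryl ester. The fallback replaces hard deprotonation by soft enolization and avoids any metal enolate. It sets out from 6 and comes back at 9. Compound 6 is treated in one operation with trimethylsilyl trifluoromethanesulfonate (about 3.3 equiv) and Et3N in diethyl ether at 0 °C. The phenol and the ketone enol are silylated first. The silyl triflate then activates the ester carbonyl, and the amine removes the γ-proton. The diene should thus form without an anionic intermediate, and the detour makes no compound outside the list (none F0).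

3. Step 2. Capture of the ketene by the phenol may be slow at the temperature needed for fragmentation, so that the ketene dimerizes, the 2-OH is acylated as well, or the α-chloro ketone product degrades on prolonged heating. The fallback changes from thermal ketene capture to a cold acylation with a preformed acid chloride. It sets out from 4 and comes back at 6. Diketene is chlorinated with Cl2 in CH2Cl2 at −30 °C to give 4-chloro-3-oxobutanoyl chloride F6. This is added to 4 with one equivalent of pyridine at −30 °C, where the more nucleophilic 4-OH should be acylated to give 6.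

**Further compounds**

F1 | step 6 | benzyl 4-chloro-3-oxobutanoate | O=C(CC(=O)CCl)OCc1ccccc1
F2 | step 6 | benzyl 4-chloro-3-(trimethylsilyloxy)but-2-enoate | C[Si](C)(C)OC(CCl)=CC(=O)OCc1ccccc1
F3 | step 6 | 1-benzyloxy-4-chloro-1,3-bis(trimethylsilyloxy)buta-1,3-diene | C[Si](C)(C)OC(OCc1ccccc1)=CC(O[Si](C)(C)C)=CCl
F4 | step 6 | benzyl 3-chloro-2-hydroxy-4-methoxy-6-methylbenzoate | COc1cc(C)c(C(=O)OCc2ccccc2)c(O)c1Cl
F5 | step 6 | 3-chloro-2-hydroxy-4-methoxy-6-methylbenzoic acid | COc1cc(C)c(C(=O)O)c(O)c1Cl
F0 | step 4 | none | none
F6 | step 2 | 4-chloro-3-oxobutanoyl chloride | O=C(Cl)CC(=O)CCl
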